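The earlier runs and the new flask are calculated for an exercise; scatter was added.

**Counting partner.** The easy step is to count coupling partner, taking one per molecule of target. Larch and Saturday's flask look nearly alike: both get 15.0 mM of partner and 1.00 mM of capture agent, and they differ in substrate, 15 mM against 10 mM. Saturday's, Monday's and Thursday's are one recipe stopped at different times.

| flask | substrate | coupling partner | capture agent | remark | time |
|---|---|---|---|---|---|
| alder | 6.7 mM | 15 mM | 1 mM | run made earlier |  |
| larch | 15 mM | 15 mM | 1 mM | run made earlier |  |
| cedar | 10 mM | 15 mM | 2 mM | run made earlier |  |
| Saturday's | 10 mM | 15.0 mM | 1.00 mM |  | 12 min |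
| Monday's | 10 mM | 15.0 mM | 1.00 mM |  | 25 min |
| Thursday's | 10 mM | 15.0 mM | 1.00 mM |  | 50 min |

- alder (time / min: target / %): 1.00: 36.7; 1.33: 44.4; 2.00: 56.2; 3.00: 66.2; 5.00: 78.1; 8.00: 83.2; 12.0: 86.7
- larch (time / min: target / %): 0.667: 22.9; 2.00: 44.0; 3.00: 53.3; 5.00: 61.5; 8.00: 69.7; 10.0: 72.7; 12.0: 73.1
- cedar (time / min: target / %): 1.00: 32.6; 2.00: 49.6; 3.00: 61.7; 6.00: 73.9; 12.0: 80.4

(readings scatter by 1 percentage point)

- the analysis behind the earlier runs scatters by 1 percentage point, standard deviation

* which of the two there is more of at the end, Saturday's (side product / target)
* which of the two there is more of at the end, Monday's (side product / target)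
* which of the two there is more of at the end, Thursday's (side product / target)
* target at the end, in percent of the substrate charged, Saturday's
* target at the end, in percent of the substrate charged, Monday's
* target at the end, in percent of the substrate charged, Thursday's

**Larch's partner.** From 10.0 min to 12.0 min larch moves by 0.4 percentage points, against a scatter of 1 point, so these two readings cannot tell a stall from a slow rise. At its last reading larch's target holds 11.0 mM of the 15 mM of partner charged, and the other 4.04 mM is either still free or gone elsewhere.

**Partner roof.** This gives me a rule: the partner roof, the partner charge divided by the substrate charged, is the highest target that partner can pay for at one partner per target. For Saturday's recipe it is 150 %, against 100 % for larch. Larch has no spare partner on this count, but Saturday's recipe has, because its 15.0 mM of partner is more than its 10 mM of substrate. Substrate should therefore be the limiting reagent in Saturday's recipe.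

**My reckoning.** Alder's target reads 86.7 % at its last reading, more than the 83.2 % before it, so I expect all three flasks to hold near that level, with target ahead of side product.

**The forecast.** Here I part from the forecast, which reads the shortfall as “target being consumed by something formed alongside it, once the small capture charge is used up”. It gives 79 %, 62 % and 35 % for Saturday's, Monday's and Thursday's, with side product ahead in Thursday's.

**The flask.** Target stands at 84.0 % in Saturday's, 86.4 % in Monday's and 86.5 % in Thursday's.

    substrate + coupling partner ⇌ intermediate A (K = 84.0 M⁻¹, k = 2.30 M⁻¹ s⁻¹)
    coupling partner + intermediate A → side product (k = 11.0 M⁻¹ s⁻¹)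
    substrate → intermediate B (k = 0.300 s⁻¹)
    coupling partner + intermediate B → target (k = 0.710 M⁻¹ s⁻¹)
    capture agent + intermediate B → trapped intermediate (k = 0.480 M⁻¹ s⁻¹)

Thursday's target lies under its roof of 150 %, with 31.1 % of its charged partner still free. A neighbour of Saturday's charged with 40 mM of substrate has a roof of 37.5 %, and it ends below that at 24.0 % target, with 0 % of its partner left and 66.7 % of its substrate charge standing as intermediate B.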